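**Retrosynthetic overview**

1. The strategy rests on ring A of the flavone: C5, C7 and C8a carry oxygen and C4a carries the acyl carbon C4, the 1,3,5-trioxygenated acylbenzene pattern that a folded poly-β-carbonyl chain gives. Ring B (2′,5′-dihydroxy-4′-methoxyphenyl) is carried as its dibenzyl ether.
2. Last operations: debenzylation, 5-O-methylation, and closure of ring C (O1–C2 bond) by cyclodehydration of the o-hydroxyaryl 1,3-diketone 14.
3. Ring A: the C4a–C5 bond is made by Claisen closure of chain carbon C6 onto ester carbon C1 of methyl (E)-9-aryl-3,8-dimethoxy-5,7,9-trioxonon-2-enoate 13. Ester 13 is released in the flask from its enol lactone, the 4-methoxy-2-pyranone 12, because the doubly activated C4 methylene of an open 3-methoxyglutaconate ester would protonate any carbanion used to build the chain.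
4. Pyranone 12 comes from 4-methoxy-6-methyl-2-pyranone 8 by two acylations: methoxyacetylation of the lithiated methyl group (chain C6–C7), then aroylation of the dianion (chain C8–C9) with the ring B Weinreb amide 5, made from methoxyhydroquinone 1.
5. Ring order: ring B is bought, ring A is formed in step 7, ring C in step 8.

Key step: step 7

Remark: compounds 12, 13 and 14 carry a CH(OMe) carbon between two carbonyl groups; it is racemic and enolizable and becomes sp2 (C3) in step 8, so the target has no stereocenter to control.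

**Route**

Step 1
Reactants: 1 methoxyhydroquinone (2-methoxybenzene-1,4-diol)
Product: 2 1,4-bis(benzyloxy)-2-methoxybenzene
Conditions: BnBr (2.4 equiv), K2CO3, DMF, 60 °C, argon
Reagents that add atoms: benzyl bromide, BrCc1ccccc1
Why: Williamson etherification (SN2 of both potassium phenoxides on benzyl bromide), run in degassed solvent so that the hydroquinone is not oxidized before it is capped.

Step 2
Reactants: 2 1,4-bis(benzyloxy)-2-methoxybenzene
Product: 3 1,4-bis(benzyloxy)-2-bromo-5-methoxybenzene
Conditions: NBS, MeCN, 0 °C → rt, dark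
Reagents that add atoms: N-bromosuccinimide, O=C1CCC(=O)N1Br
Why: Electrophilic aromatic bromination should go to the carbon para to the methoxy group and ortho to a benzyloxy group, the most activated and least hindered position, as in the bromination of 1,2,4-trimethoxybenzene.

Step 3
Reactants: 3 1,4-bis(benzyloxy)-2-bromo-5-methoxybenzene
Product: 5 2,5-bis(benzyloxy)-N,4-dimethoxy-N-methylbenzamide, via aryllithium 4 (not isolated)
Conditions: n-BuLi, THF, −78 °C; then cannulated into ClC(O)N(OMe)Me, THF, −78 → 0 °C
Reagents that add atoms: N-methoxy-N-methylcarbamoyl chloride, CON(C)C(=O)Cl; n-butyllithium, CCCC[Li] (supplies only the lithium of 4)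
Why: Bromine–lithium exchange followed by acyl substitution on the carbamoyl chloride gives the Weinreb amide, and inverse addition keeps the aryllithium from adding to the amide already formed.

Step 4
Reactants: 6 methoxyacetyl chloride
Product: 7 N,2-dimethoxy-N-methylacetamide
Conditions: MeNHOMe·HCl, Et3N (2.2 equiv), CH2Cl2, 0 °C → rt
Reagents that add atoms: N,O-dimethylhydroxylamine hydrochloride, CNOC.Cl
Why: N-acylation of the hydroxylamine by the acid chloride (Weinreb amide formation).

Step 5
Reactants: 8 4-methoxy-6-methyl-2H-pyran-2-one; 7 N,2-dimethoxy-N-methylacetamide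
Product: 10 4-methoxy-6-(3-methoxy-2-oxopropyl)-2H-pyran-2-one, via lithiomethylpyranone 9 (not isolated)
Conditions: LiN(i-Pr)2 (1.1 equiv), THF, −78 °C; then 7, −78 → −40 °C; 1 M HCl
Reagents that add atoms: lithium diisopropylamide, CC(C)N([Li])C(C)C (supplies only the lithium of 9)
Why: Lateral lithiation of the vinylogous C6-methyl group followed by Weinreb ketone synthesis, in which the chelated tetrahedral adduct holds back the more acidic product ketone until the quench.

Step 6
Reactants: 10 4-methoxy-6-(3-methoxy-2-oxopropyl)-2H-pyran-2-one; 5 2,5-bis(benzyloxy)-N,4-dimethoxy-N-methylbenzamide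
Product: 12 6-{4-[2,5-bis(benzyloxy)-4-methoxyphenyl]-3-methoxy-2,4-dioxobutyl}-4-methoxy-2H-pyran-2-one, via dilithio dianion 11 (not isolated)
Conditions: LiN(i-Pr)2 (2.2 equiv), THF, −78 → −30 °C; then 5, −78 → −20 °C; 1 M HCl
Reagents that add atoms: lithium diisopropylamide, CC(C)N([Li])C(C)C (supplies only the lithium atoms of 11)
Why: Hauser–Harris dianion acylation, in which the second deprotonation falls on the methoxymethylene carbon and this more basic terminus of the 1,3-dianion attacks the Weinreb amide, whose tetrahedral adduct prevents over-addition while benzyl ethers and pyranone tolerate the cold amide base.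

Step 7
Reactants: 12 6-{4-[2,5-bis(benzyloxy)-4-methoxyphenyl]-3-methoxy-2,4-dioxobutyl}-4-methoxy-2H-pyran-2-one
Product: 14 1-[2,5-bis(benzyloxy)-4-methoxyphenyl]-3-(2,6-dihydroxy-4-methoxyphenyl)-2-methoxypropane-1,3-dione, via open-chain enol ether ester 13 (not isolated)
Conditions: Mg(OMe)2 (5 equiv), MeOH, rt then reflux, argon; cold 1 M HCl
Reagents that add atoms: magnesium methoxide in methanol, CO[Mg]OC (supplies only the ester methoxyl of 13, which leaves again in the ring closure)
Why: Mg(OMe)2 should first deprotonate the side-chain β-dicarbonyl unit, and methoxide then opens the lactone of 12 at C2 to the magnesium chelate of 13, in which the former ring double bond is the E enol ether, so the ester carbon (chain C1) lies cis to chain C4 and within reach of the chelated C5–C6–C7 enolate. Carbon C6 of that enolate (the future C4a) attacks the ester carbonyl, methoxide is expelled, and the ring enolizes to the aromatic 2,6-dihydroxy-4-methoxyphenyl ketone, which makes the C–C bond formation irreversible. The closest known reaction type is the Mg(OMe)2-mediated conversion of 6-(2-oxoalkyl)-4-methoxy-2-pyranones into acylphloroglucinol monomethyl ethers, the biomimetic Claisen (Dieckmann-type) cyclization of 3,5,7-triketo esters. Ring A closes in a 6-exo-trig mode (enolate carbon onto an exocyclic ester carbonyl), and no stereocenter is formed. The step needs C-acylation through C6 rather than aldol folding or lactone re-closure: the enol ether removes the chain C3 carbonyl as an electrophile and leaves C2 non-nucleophilic, the E geometry inherited from the pyranone ring presets the C1/C6 proximity, and the magnesium chelate localizes the nucleophile on C6 while re-closure to 12 stays reversible.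

Step 8
Reactants: 14 1-[2,5-bis(benzyloxy)-4-methoxyphenyl]-3-(2,6-dihydroxy-4-methoxyphenyl)-2-methoxypropane-1,3-dione
Product: 16 2-[2,5-bis(benzyloxy)-4-methoxyphenyl]-5-hydroxy-3,7-dimethoxy-4H-chromen-4-one, via hemiketal 15 (not isolated)
Conditions: TsOH·H2O (0.2 equiv), toluene, 90 °C
Reagents that add atoms: none
Why: Acid-catalysed cyclodehydration of an o-hydroxyaryl 1,3-diketone (the closing stage of a Baker–Venkataraman flavone synthesis), in which a phenol oxygen adds 6-exo-trig to the ring B ketone and hemiketal 15 loses water across C2–C3; the two ring A hydroxyls are equivalent, so only one flavone can form, and catalytic sulfonic acid should spare the benzyl ethers.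

Step 9
Reactants: 16 2-[2,5-bis(benzyloxy)-4-methoxyphenyl]-5-hydroxy-3,7-dimethoxy-4H-chromen-4-one
Product: 17 2-[2,5-bis(benzyloxy)-4-methoxyphenyl]-3,5,7-trimethoxy-4H-chromen-4-one
Conditions: Me2SO4 (3 equiv), K2CO3, acetone, reflux
Reagents that add atoms: dimethyl sulfate, COS(=O)(=O)OC
Why: O-methylation (SN2 on dimethyl sulfate) of the hydrogen-bonded 5-hydroxyl, the only free hydroxyl present, which needs excess reagent and prolonged reflux.

Step 10
Reactants: 17 2-[2,5-bis(benzyloxy)-4-methoxyphenyl]-3,5,7-trimethoxy-4H-chromen-4-one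
Product: 18 5-O-methyloxyayanin A, 2-(2,5-dihydroxy-4-methoxyphenyl)-3,5,7-trimethoxy-4H-chromen-4-one
Conditions: H2 (1 atm), Pd/C (10 wt% Pd), EtOAc–MeOH, rt; filtered and concentrated under argon
Reagents that add atoms: none
Why: Catalytic hydrogenolysis of the two benzyl aryl ethers, under which the tetrasubstituted C2=C3 bond and the methyl ethers should be inert, with an oxygen-free work-up to protect the hydroquinone.

**Compound list**

1 | methoxyhydroquinone (2-methoxybenzene-1,4-diol) | COc1cc(O)ccc1O | starting material
2 | 1,4-bis(benzyloxy)-2-methoxybenzene | COc1cc(OCc2ccccc2)ccc1OCc1ccccc1 | intermediate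
3 | 1,4-bis(benzyloxy)-2-bromo-5-methoxybenzene | COc1cc(OCc2ccccc2)c(Br)cc1OCc1ccccc1 | intermediate
4 | [2,5-bis(benzyloxy)-4-methoxyphenyl]lithium (formed in the flask, not isolated) | COc1cc(OCc2ccccc2)c([Li])cc1OCc1ccccc1 | intermediate
5 | 2,5-bis(benzyloxy)-N,4-dimethoxy-N-methylbenzamide | CON(C)C(=O)c1cc(OCc2ccccc2)c(OC)cc1OCc1ccccc1 | intermediate
6 | methoxyacetyl chloride | COCC(=O)Cl | starting material
7 | N,2-dimethoxy-N-methylacetamide | COCC(=O)N(C)OC | intermediate
8 | 4-methoxy-6-methyl-2H-pyran-2-one | COc1cc(C)oc(=O)c1 | starting material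
9 | 6-(lithiomethyl)-4-methoxy-2H-pyran-2-one (formed in the flask, not isolated) | COc1cc(C[Li])oc(=O)c1 | intermediate
10 | 4-methoxy-6-(3-methoxy-2-oxopropyl)-2H-pyran-2-one | COCC(=O)Cc1cc(OC)cc(=O)o1 | intermediate
11 | dilithio dianion of 10, lithium enolate toward the pyranylmethylene carbon and C-lithiated at the methoxymethylene carbon (formed in the flask, not isolated) | [Li]C(OC)C(O[Li])=Cc1cc(OC)cc(=O)o1 | intermediate
12 | 6-{4-[2,5-bis(benzyloxy)-4-methoxyphenyl]-3-methoxy-2,4-dioxobutyl}-4-methoxy-2H-pyran-2-one (racemic, labile CH(OMe) carbon) | COc1cc(CC(=O)C(OC)C(=O)c2cc(OCc3ccccc3)c(OC)cc2OCc2ccccc2)oc(=O)c1 | intermediate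
13 | methyl (E)-9-[2,5-bis(benzyloxy)-4-methoxyphenyl]-3,8-dimethoxy-5,7,9-trioxonon-2-enoate (present as its magnesium chelate, not isolated; racemic at C8) | COC(=O)/C=C(/OC)CC(=O)CC(=O)C(OC)C(=O)c1cc(OCc2ccccc2)c(OC)cc1OCc1ccccc1 | intermediate
14 | 1-[2,5-bis(benzyloxy)-4-methoxyphenyl]-3-(2,6-dihydroxy-4-methoxyphenyl)-2-methoxypropane-1,3-dione (racemic, labile CH(OMe) carbon) | COc1cc(O)c(C(=O)C(OC)C(=O)c2cc(OCc3ccccc3)c(OC)cc2OCc2ccccc2)c(O)c1 | intermediate
15 | 2-[2,5-bis(benzyloxy)-4-methoxyphenyl]-2,5-dihydroxy-3,7-dimethoxy-2,3-dihydro-4H-chromen-4-one (diastereomer mixture, not isolated; both centers are lost on dehydration) | COc1cc(O)c2c(c1)OC(O)(c1cc(OCc3ccccc3)c(OC)cc1OCc1ccccc1)C(OC)C2=O | intermediate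
16 | 2-[2,5-bis(benzyloxy)-4-methoxyphenyl]-5-hydroxy-3,7-dimethoxy-4H-chromen-4-one | COc1cc(O)c2c(c1)oc(-c1cc(OCc3ccccc3)c(OC)cc1OCc1ccccc1)c(OC)c2=O | intermediate
17 | 2-[2,5-bis(benzyloxy)-4-methoxyphenyl]-3,5,7-trimethoxy-4H-chromen-4-one | COc1cc(OC)c2c(c1)oc(-c1cc(OCc3ccccc3)c(OC)cc1OCc1ccccc1)c(OC)c2=O | intermediate
18 | 5-O-methyloxyayanin A, 2-(2,5-dihydroxy-4-methoxyphenyl)-3,5,7-trimethoxy-4H-chromen-4-one | COc1cc(OC)c2c(=O)c(OC)c(-c3cc(O)c(OC)cc3O)oc2c1 | target

**Step count**

Total: 10 steps. Longest linear sequence: 8 steps (steps 1, 2, 3, 6, 7, 8, 9, 10).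

**Steps most likely to fail**

Step 7. The chain may fold through other atoms (aldol closure of chain C4 onto the aryl ketone, or addition–elimination of C8 at the enol ether carbon). Methoxide may also cleave the 2-methoxy-1,3-diketone by retro-Claisen fragmentation, or the opened ester may simply relactonize without closing. The fallback gives up the chain folding, takes ring A from a bought phenol and makes the diketone by acyl migration; it sets out from 3 and 6 and comes back at 17. Aryllithium 4, generated from 3 as in step 3, is carboxylated with CO2 to 2,5-bis(benzyloxy)-4-methoxybenzoic acid F1. Commercial 3,5-dimethoxyphenol (COc1cc(O)cc(OC)c1) is acylated with 6 under BF3·OEt2 (O-acylation, then Fries shift to the chelated ortho position) to 1-(2-hydroxy-4,6-dimethoxyphenyl)-2-methoxyethan-1-one F2. Esterification of F1 with F2 (EDC·HCl, DMAP, CH2Cl2) should give 3,5-dimethoxy-2-(methoxyacetyl)phenyl 2,5-bis(benzyloxy)-4-methoxybenzoate F3. Baker–Venkataraman rearrangement (LiN(SiMe3)2, THF, −20 °C → rt) should then give 1-[2,5-bis(benzyloxy)-4-methoxyphenyl]-3-(2-hydroxy-4,6-dimethoxyphenyl)-2-methoxypropane-1,3-dione F4. Cyclodehydration under the conditions of step 8 leads directly to 17, so steps 5 to 9 are bypassed.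

Step 6. The hindered, electron-rich amide 5 may react too slowly, so that the dianion is lost to proton transfer, or acylation may occur through the pyranylmethylene carbon or on oxygen. The fallback replaces the acyl donor by an aldehyde and adjusts the oxidation level afterwards; it sets out from 2 and 10 and comes back at 12. Vilsmeier–Haack formylation of 2 (POCl3, DMF, 60 °C) para to the methoxy group should give 2,5-bis(benzyloxy)-4-methoxybenzaldehyde F5. Dianion 11, generated from 10 as in step 6, adds to it at −78 °C through the methoxymethylene terminus to give 6-{4-[2,5-bis(benzyloxy)-4-methoxyphenyl]-4-hydroxy-3-methoxy-2-oxobutyl}-4-methoxy-2H-pyran-2-one F6, a diastereomer mixture of no consequence. Oxidation with Dess–Martin periodinane (NaHCO3, CH2Cl2) then gives 12.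

Step 5. Premature collapse of the tetrahedral adduct, or proton transfer from the methoxymethylene group of 7, may quench lithiomethylpyranone 9, which would return 8 and give doubly acylated material. The fallback uses aldehyde addition and oxidation in place of acyl substitution; it sets out from 8 and comes back at 10. Species 9, generated from 8 as in step 5, is added to methoxyacetaldehyde (COCC=O) at −78 °C to give 6-(2-hydroxy-3-methoxypropyl)-4-methoxy-2H-pyran-2-one F7, whose alkoxide is neither acidic nor able to collapse. Dess–Martin oxidation of this alcohol then gives 10.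

**Further compounds**

F1 | step 7 | 2,5-bis(benzyloxy)-4-methoxybenzoic acid | OC(=O)c1cc(OCc2ccccc2)c(OC)cc1OCc1ccccc1
F2 | step 7 | 1-(2-hydroxy-4,6-dimethoxyphenyl)-2-methoxyethan-1-one | COCC(=O)c1c(O)cc(OC)cc1OC
F3 | step 7 | 3,5-dimethoxy-2-(methoxyacetyl)phenyl 2,5-bis(benzyloxy)-4-methoxybenzoate | COCC(=O)c1c(OC)cc(OC)cc1OC(=O)c1cc(OCc2ccccc2)c(OC)cc1OCc1ccccc1
F4 | step 7 | 1-[2,5-bis(benzyloxy)-4-methoxyphenyl]-3-(2-hydroxy-4,6-dimethoxyphenyl)-2-methoxypropane-1,3-dione | COc1cc(O)c(C(=O)C(OC)C(=O)c2cc(OCc3ccccc3)c(OC)cc2OCc2ccccc2)c(OC)c1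
F5 | step 6 | 2,5-bis(benzyloxy)-4-methoxybenzaldehyde | O=Cc1cc(OCc2ccccc2)c(OC)cc1OCc1ccccc1
F6 | step 6 | 6-{4-[2,5-bis(benzyloxy)-4-methoxyphenyl]-4-hydroxy-3-methoxy-2-oxobutyl}-4-methoxy-2H-pyran-2-one (diastereomer mixture) | COc1cc(CC(=O)C(OC)C(O)c2cc(OCc3ccccc3)c(OC)cc2OCc2ccccc2)oc(=O)c1
F7 | step 5 | 6-(2-hydroxy-3-methoxypropyl)-4-methoxy-2H-pyran-2-one (racemic) | COCC(O)Cc1cc(OC)cc(=O)o1
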